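The cyclohexanone ring of the target (C1–C2–C3–C4–C5–C8, IUPAC locants of the bicyclo[3.2.1]octan-2-one) is cut at C3–C4 and C1–C8. This pairs the α,α′-dimethoxy ketone C1–C2–C3 (an oxyallyl synthon) with C4H2 and C8H(OH), which sit 1,3 to each other on quaternary C5 (a homoenolate synthon, masked as a cyclopropyl silyl ether). In the key step catalytic Me3SiOSO2CF3 turns an enol-silane acetal into a 2-siloxyallyl cation; the cyclopropane attacks it (C3–C4, seven-membered ring) and the silyl oxocarbenium ion set free is trapped across the ring by the enol silane (C1–C8). The precursor is an open-chain cyclopropane built from (S)-β-methyl-γ-butyrolactone.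

Key step: step 10

Assumption: (S)-4-methyloxolan-2-one 1 is taken as a purchasable chiral-pool lactone.
Remark: bicyclic compounds carry the locants of the target name (C1 methoxy bridgehead, C2 carbonyl, C3 CH(OMe), C4 CH2, C5 allyl bridgehead, C6 CHMe, C7 CHAr, C8 carbinol bridge).

Step 1
Reactants: 1 (S)-4-methyloxolan-2-one
Product: 2 (3S,4S)-4-methyl-3-(prop-2-en-1-yl)oxolan-2-one
Conditions: LiN(i-Pr)2, THF, −78 °C; allyl bromide, −78 → −30 °C
Reagents that add atoms: allyl bromide C=CCBr
Why: Alkylation of the lithium lactone enolate should occur trans to the C4 methyl group (enolate alkylation), and the new centre is only provisional because it is enolized again in step 2.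

Step 2
Reactants: 2 (3S,4S)-4-methyl-3-(prop-2-en-1-yl)oxolan-2-one
Product: 3 (3S,4S)-3-(iodomethyl)-4-methyl-3-(prop-2-en-1-yl)oxolan-2-one
Conditions: LiN(i-Pr)2, THF/DMPU, −78 °C; CH2I2, −78 → 0 °C
Reagents that add atoms: diiodomethane ICI
Why: A second enolate alkylation (iodomethylation) should build the quaternary carbon with the electrophile entering anti to the adjacent methyl group, so that CH2I is trans and allyl cis to it (the future C5 configuration); the neopentyl iodide formed cannot eliminate or be displaced further.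

Step 3
Reactants: 3 (3S,4S)-3-(iodomethyl)-4-methyl-3-(prop-2-en-1-yl)oxolan-2-one
Product: 4 (3S,4S)-3-(iodomethyl)-4-methyl-3-(prop-2-en-1-yl)oxolan-2-ol (both C2 epimers)
Conditions: i-Bu2AlH, CH2Cl2, −78 °C; Rochelle salt work-up
Reagents that add atoms: none
Why: Partial reduction of the lactone with i-Bu2AlH at low temperature should stop at the lactol because the tetrahedral aluminate is stable there, and the neopentyl iodide and the alkene are inert to the hydride.

Step 4
Reactants: 4 (3S,4S)-3-(iodomethyl)-4-methyl-3-(prop-2-en-1-yl)oxolan-2-ol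
Product: 6 triethyl{[(2S)-2-(prop-2-en-1-yl)-2-[(2S)-1-(triethylsilyloxy)propan-2-yl]cyclopropyl]oxy}silane (both cyclopropane C1 epimers), via dilithium cyclopropanolate alkoxide 5 (not isolated)
Conditions: t-BuLi (3.1 equiv), Et2O/pentane, −78 → 0 °C; Et3SiCl, THF, 0 °C
Reagents that add atoms: chlorotriethylsilane CC[Si](Cl)(CC)CC
Why: Lithium–iodine exchange gives the β-lithio aldehyde (open form of the lithium lactolate), which should collapse by 3-exo-trig addition to the carbonyl group to the cyclopropanolate, the usual fate of an aldehyde homoenolate, after which both alkoxides are silylated; the carbinol centre forms as a mixture that is erased in step 10.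

Step 5
Reactants: 6 triethyl{[(2S)-2-(prop-2-en-1-yl)-2-[(2S)-1-(triethylsilyloxy)propan-2-yl]cyclopropyl]oxy}silane
Product: 7 (2S)-2-[(1S)-1-(prop-2-en-1-yl)-2-(triethylsilyloxy)cyclopropyl]propanal
Conditions: (COCl)2, Me2SO, CH2Cl2, −78 °C; Et3N, −78 → −20 °C
Reagents that add atoms: none
Why: Swern conditions should convert the primary triethylsilyl ether directly into the aldehyde (selective oxidative desilylation), whereas the hindered cyclopropyl silyl ether is not attacked.

Step 6
Reactants: 8 diethyl (methoxymethyl)phosphonate; 9 methyl 2,2-dimethoxyacetate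
Product: 10 diethyl (1,3,3-trimethoxy-2-oxopropyl)phosphonate (racemic)
Conditions: LiN(i-Pr)2 (2.1 equiv), THF, −78 °C; 9, −78 → 0 °C; AcOH
Reagents that add atoms: none
Why: Claisen-type acylation of the α-lithiated phosphonate by the ester should be driven by deprotonation of the β-keto phosphonate formed, which is why two equivalents of base are used.

Step 7
Reactants: 7 (2S)-2-[(1S)-1-(prop-2-en-1-yl)-2-(triethylsilyloxy)cyclopropyl]propanal; 10 diethyl (1,3,3-trimethoxy-2-oxopropyl)phosphonate
Product: 11 (3Z,5R)-1,1,3-trimethoxy-5-[(1S)-1-(prop-2-en-1-yl)-2-(triethylsilyloxy)cyclopropyl]hex-3-en-2-one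
Conditions: LiCl, DBU, MeCN, 0 → 25 °C
Reagents that add atoms: none
Why: Horner–Wadsworth–Emmons olefination under Masamune–Roush conditions should be mild enough not to epimerize the α-stereocentre of 7, and the alkene geometry is of no consequence because allylic 1,3-strain operates for either isomer in step 9.

Step 8
Reactants: 12 5-bromo-2-methoxyphenol
Product: 13 (5-bromo-2-methoxyphenoxy)tri(propan-2-yl)silane
Conditions: i-Pr3SiCl, imidazole, DMF, 25 °C
Reagents that add atoms: chlorotri(propan-2-yl)silane CC(C)[Si](Cl)(C(C)C)C(C)C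
Why: Imidazole-promoted silylation of the phenol gives a bulky, weakly donating aryl silyl ether that should survive every later step up to step 11.

Step 9
Reactants: 11 (3Z,5R)-1,1,3-trimethoxy-5-[(1S)-1-(prop-2-en-1-yl)-2-(triethylsilyloxy)cyclopropyl]hex-3-en-2-one; 13 (5-bromo-2-methoxyphenoxy)tri(propan-2-yl)silane
Product: 15 {[(2Z,4S,5R)-1,1,3-trimethoxy-4-{4-methoxy-3-[tri(propan-2-yl)silyloxy]phenyl}-5-[(1S)-1-(prop-2-en-1-yl)-2-(triethylsilyloxy)cyclopropyl]hex-2-en-2-yl]oxy}trimethylsilane, via aryl Grignard reagent 14 (not isolated)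
Conditions: 13, Mg, LiCl, THF, 25 °C; CuBr·SMe2 (10 mol %), Me3SiCl, 11, THF, −78 → −40 °C; Et3N
Reagents that add atoms: chlorotrimethylsilane C[Si](C)(C)Cl
Why: Copper-catalysed conjugate addition of the aryl Grignard reagent with silyl chloride trapping should set C4 of the chain (future C7) as 4S, because the fully substituted α-carbon enforces the allylic 1,3-strain conformer with the allylic C–H in the alkene plane and the aryl group then adds anti to the quaternary cyclopropyl carbon; the chelated enolate is silylated with the methoxy group cis to the siloxy group.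

Step 10
Reactants: 15 {[(2Z,4S,5R)-1,1,3-trimethoxy-4-{4-methoxy-3-[tri(propan-2-yl)silyloxy]phenyl}-5-[(1S)-1-(prop-2-en-1-yl)-2-(triethylsilyloxy)cyclopropyl]hex-2-en-2-yl]oxy}trimethylsilane
Product: 18 (1S,3R,5S,6R,7S,8S)-1,3-dimethoxy-7-{4-methoxy-3-[tri(propan-2-yl)silyloxy]phenyl}-6-methyl-5-(prop-2-en-1-yl)-8-(triethylsilyloxy)bicyclo[3.2.1]octan-2-one, via siloxyallyl cation triflate 16 (not isolated), via silyl oxocarbenium triflate 17 (not isolated)
Conditions: Me3SiOSO2CF3 (0.2 equiv), 2,6-di-tert-butyl-4-methylpyridine (0.3 equiv), CH2Cl2 (0.01 M), −78 → −40 °C; Et3N, aq. NaHCO3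
Reagents that add atoms: none
Why: Proposed new method: Me3SiOSO2CF3 removes one acetal methoxy group of 15 to give the 1,3-dimethoxy-2-siloxyallyl cation 16, whose unsubstituted oxocarbenium carbon (future C3) is attacked by the CH2 carbon of the cyclopropyl silyl ether (future C4) with opening of the three-membered ring to the silyl oxocarbenium ion 17, which is captured by the enol silane carbon (future C1) in a transannular Mukaiyama aldol step that forms C1–C8 and returns the silyl cation to the catalyst. The closest known reactions are the Lewis-acid cyclization of cyclopropyl silyl ethers (homoenol ethers) onto oxocarbenium ions to give seven-membered carbocycles, the use of 2-siloxyallyl cations from α-siloxy enol acetals as electrophiles and the Mukaiyama aldol reaction, and their union in one cationic formal [3+3] annulation is what is new. The seven-membered ring closes in a 7-exo-trig mode onto the C=O+ bond, and the second bond closes the cyclopentane in a 5-(enolexo)-exo-trig mode and with it the cyclohexanone in a 6-(enolendo)-exo-trig mode. C1 can only form with the configuration shown because the C6–C7 tether holds the formyl carbon over one face of the enol silane, C8 should place its silyloxy group away from the exo methyl group on C6, and C3 is expected with its methoxy group exo (3R) because the cation prefers the geometry with this methoxy group outside (corrected in step 12). The step needs attack at the C3 terminus instead of the C1 terminus of the allyl cation and no Friedel–Crafts closure by the aryl ring, which is secured because C3 is the unhindered site of ionization while C1 is fully substituted, and because the aryl positions in reach are meta to the methoxy group and next to a bulky, weakly donating silyloxy group. Acid that would protonate the cyclopropane is scavenged by the hindered pyridine.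

Step 11
Reactants: 18 (1S,3R,5S,6R,7S,8S)-1,3-dimethoxy-7-{4-methoxy-3-[tri(propan-2-yl)silyloxy]phenyl}-6-methyl-5-(prop-2-en-1-yl)-8-(triethylsilyloxy)bicyclo[3.2.1]octan-2-one
Product: 19 (1S,3R,5S,6R,7S,8S)-8-hydroxy-7-(3-hydroxy-4-methoxyphenyl)-1,3-dimethoxy-6-methyl-5-(prop-2-en-1-yl)bicyclo[3.2.1]octan-2-one
Conditions: HF·pyridine, pyridine, THF, 0 → 25 °C
Reagents that add atoms: none
Why: Fluoride cleavage of both silyl ethers under non-basic conditions should leave the β-hydroxy ketone (no retro-aldol) and C3 untouched.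

Step 12
Reactants: 19 (1S,3R,5S,6R,7S,8S)-8-hydroxy-7-(3-hydroxy-4-methoxyphenyl)-1,3-dimethoxy-6-methyl-5-(prop-2-en-1-yl)bicyclo[3.2.1]octan-2-one
Product: 21 (1S,3S,5S,6R,7S,8S)-8-hydroxy-7-(3-hydroxy-4-methoxyphenyl)-1,3-dimethoxy-6-methyl-5-(prop-2-en-1-yl)bicyclo[3.2.1]octan-2-one, via trilithium enolate 20 (not isolated)
Conditions: 19 added to LiN(i-Pr)2 (3.5 equiv), THF, −78 °C; AcOH, −78 °C
Reagents that add atoms: none
Why: Deprotonation can only give the C2–C3 enolate (C1 is quaternary), and kinetic enolate protonation should occur on the exo face, syn to and relayed by the C8 oxygen, because the endo face is shielded by the C6–C7 bridge and its endo aryl group (as in exo attack on tropinone-type bicyclo[3.2.1]octan-3-ones), which places the methoxy group endo (3S).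

Compound list
1 | (S)-4-methyloxolan-2-one | C[C@@H]1COC(=O)C1 | starting material
2 | (3S,4S)-4-methyl-3-(prop-2-en-1-yl)oxolan-2-one | C=CC[C@@H]([C@H](C)CO1)C1=O | intermediate
3 | (3S,4S)-3-(iodomethyl)-4-methyl-3-(prop-2-en-1-yl)oxolan-2-one | C=CC[C@]([C@H](C)CO1)(C1=O)CI | intermediate
4 | (3S,4S)-3-(iodomethyl)-4-methyl-3-(prop-2-en-1-yl)oxolan-2-ol, both C2 epimers | C=CC[C@]([C@H](C)CO1)(C1O)CI | intermediate
5 | dilithium (2S)-2-[(2S)-1-oxidopropan-2-yl]-2-(prop-2-en-1-yl)cyclopropan-1-olate, both C1 epimers | C=CC[C@]([C@H](C)C[O-])(C1[O-])C1.[Li+].[Li+] | intermediate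
6 | triethyl{[(2S)-2-(prop-2-en-1-yl)-2-[(2S)-1-(triethylsilyloxy)propan-2-yl]cyclopropyl]oxy}silane, both C1 epimers | C=CC[C@]([C@H](C)CO[Si](CC)(CC)CC)(C1O[Si](CC)(CC)CC)C1 | intermediate
7 | (2S)-2-[(1S)-1-(prop-2-en-1-yl)-2-(triethylsilyloxy)cyclopropyl]propanal, both epimers at the silyloxy carbon | C=CC[C@]([C@H](C)C=O)(C1O[Si](CC)(CC)CC)C1 | intermediate
8 | diethyl (methoxymethyl)phosphonate | CCOP(=O)(COC)OCC | starting material
9 | methyl 2,2-dimethoxyacetate | COC(OC)C(=O)OC | starting material
10 | diethyl (1,3,3-trimethoxy-2-oxopropyl)phosphonate (racemic) | CCOP(=O)(OCC)C(OC)C(=O)C(OC)OC | intermediate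
11 | (3Z,5R)-1,1,3-trimethoxy-5-[(1S)-1-(prop-2-en-1-yl)-2-(triethylsilyloxy)cyclopropyl]hex-3-en-2-one | C=CC[C@]([C@H](C)/C=C(\OC)C(=O)C(OC)OC)(C1O[Si](CC)(CC)CC)C1 | intermediate
12 | 5-bromo-2-methoxyphenol | COc1ccc(Br)cc1O | starting material
13 | (5-bromo-2-methoxyphenoxy)tri(propan-2-yl)silane | COc1ccc(Br)cc1O[Si](C(C)C)(C(C)C)C(C)C | intermediate
14 | {4-methoxy-3-[tri(propan-2-yl)silyloxy]phenyl}magnesium bromide | COc1ccc([Mg]Br)cc1O[Si](C(C)C)(C(C)C)C(C)C | intermediate
15 | {[(2Z,4S,5R)-1,1,3-trimethoxy-4-{4-methoxy-3-[tri(propan-2-yl)silyloxy]phenyl}-5-[(1S)-1-(prop-2-en-1-yl)-2-(triethylsilyloxy)cyclopropyl]hex-2-en-2-yl]oxy}trimethylsilane | C=CC[C@]([C@H](C)[C@@H](c1ccc(OC)c(O[Si](C(C)C)(C(C)C)C(C)C)c1)/C(OC)=C(/O[Si](C)(C)C)C(OC)OC)(C2O[Si](CC)(CC)CC)C2 | intermediate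
16 | 1,3-dimethoxy-2-(trimethylsiloxy)allyl cation of 15 (O-methyl oxocarbenium form), trifluoromethanesulfonate | C=CC[C@]([C@H](C)[C@@H](c1ccc(OC)c(O[Si](C(C)C)(C(C)C)C(C)C)c1)/C(OC)=C(/O[Si](C)(C)C)C=[O+]C)(C2O[Si](CC)(CC)CC)C2.[O-]S(=O)(=O)C(F)(F)F | intermediate
17 | O-triethylsilyl oxocarbenium ion of the 1-formylcyclohept-4-ene enol silane (C3–C4 bond formed), trifluoromethanesulfonate | C=CC[C@]1(C=[O+][Si](CC)(CC)CC)C[C@@H](OC)C(O[Si](C)(C)C)=C(OC)[C@H](c2ccc(OC)c(O[Si](C(C)C)(C(C)C)C(C)C)c2)[C@H]1C.[O-]S(=O)(=O)C(F)(F)F | intermediate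
18 | (1S,3R,5S,6R,7S,8S)-1,3-dimethoxy-7-{4-methoxy-3-[tri(propan-2-yl)silyloxy]phenyl}-6-methyl-5-(prop-2-en-1-yl)-8-(triethylsilyloxy)bicyclo[3.2.1]octan-2-one | C=CC[C@]12C[C@@H](OC)C(=O)[C@](OC)([C@H](c3ccc(OC)c(O[Si](C(C)C)(C(C)C)C(C)C)c3)[C@H]1C)[C@H]2O[Si](CC)(CC)CC | intermediate
19 | (1S,3R,5S,6R,7S,8S)-8-hydroxy-7-(3-hydroxy-4-methoxyphenyl)-1,3-dimethoxy-6-methyl-5-(prop-2-en-1-yl)bicyclo[3.2.1]octan-2-one (C3 epimer of the target) | C=CC[C@]12C[C@@H](OC)C(=O)[C@](OC)([C@H](c3ccc(OC)c(O)c3)[C@H]1C)[C@H]2O | intermediate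
20 | trilithium C2–C3 enolate, C8 alkoxide and phenoxide of 19 | C=CC[C@]12CC(OC)=C([O-])[C@](OC)([C@H](c3ccc(OC)c([O-])c3)[C@H]1C)[C@H]2[O-].[Li+].[Li+].[Li+] | intermediate
21 | (1S,3S,5S,6R,7S,8S)-8-hydroxy-7-(3-hydroxy-4-methoxyphenyl)-1,3-dimethoxy-6-methyl-5-(prop-2-en-1-yl)bicyclo[3.2.1]octan-2-one | C=CC[C@]12C[C@H](OC)C(=O)[C@](OC)([C@H](c3ccc(OC)c(O)c3)[C@H]1C)[C@H]2O | target

Total step count: 12. Longest linear sequence: 10 steps (steps 1–5, 7, 9–12).

Steps most likely to fail

Step 10 (Proposed new method). The cyclopropane carbon may attack the substituted C1 terminus of the allyl cation in a five-membered closure, the aryl ring may close by Friedel–Crafts alkylation, or protonolysis may open the cyclopropane before any C–C bond forms. The fallback uses known chemistry in separate stages; it sets out from enone 11 (with Grignard reagent 14 made from 13 as in step 9) and comes back to the route at 19. Copper-catalysed addition of 14 to 11 without Me3SiCl, followed by an acetic acid quench, should give the acyclic keto acetal F1. Me3SiOSO2CF3 (or TiCl4) in CH2Cl2 at −78 °C then ionizes the acetal of F1, which now lies next to a ketone and is not part of an allyl cation, so only C3 is electrophilic; the cyclopropyl silyl ether closes onto it in the known homoenol-ether manner to the formyl cycloheptanone F2. A reversible DBU-mediated intramolecular aldol reaction of F2, in which only the C1 enolate can reach the aldehyde in a five-membered mode, should give the aryl silyl ether F3, and HF·pyridine as in step 11 returns to 19.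

Step 12. Facial selectivity in the kinetic protonation may be poor, or the enolate may return to the more stable exo-methoxy epimer. The fallback sets out from 18 and comes back at 21, and sets C3 by an enzyme instead of by an achiral proton source. LiN(i-Pr)2 followed by N-tert-butylbenzenesulfinimidoyl chloride (Mukaiyama dehydrogenation) should give the silyl-protected C3–C4 enone F4, and HF·pyridine the free enone F5. An ene-reductase of the old yellow enzyme family (flavin-dependent, NADPH recycled by an alcohol dehydrogenase with propan-2-ol), chosen by screening, then adds hydride to C4 and a proton to C3 of F5. It should reduce only the conjugated alkene and leave the allyl group, giving 21.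

Step 9. Conjugate addition may be slow at the hindered β-carbon of the electron-rich α-methoxy enone, so that 1,2-addition or loss of facial control takes over. The fallback sets out from 13 and 11 and comes back at 15. n-BuLi then ZnCl2 convert 13 into the arylzinc chloride F6. F6 adds to 11 under rhodium catalysis ([RhCl(binap)]2, the ligand enantiomer chosen to reinforce the substrate bias) in THF in the presence of Me3SiCl, a known aprotic variant of the Hayashi–Miyaura reaction that delivers the silyl enol ether 15 directly.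

Further compounds
F1 | step 10 | (4S,5R)-1,1,3-trimethoxy-4-{4-methoxy-3-[tri(propan-2-yl)silyloxy]phenyl}-5-[(1S)-1-(prop-2-en-1-yl)-2-(triethylsilyloxy)cyclopropyl]hexan-2-one (C3 epimers) | C=CC[C@]([C@H](C)[C@@H](c1ccc(OC)c(O[Si](C(C)C)(C(C)C)C(C)C)c1)C(OC)C(=O)C(OC)OC)(C2O[Si](CC)(CC)CC)C2
F2 | step 10 | (1S,2R,3S)-4,6-dimethoxy-3-{4-methoxy-3-[tri(propan-2-yl)silyloxy]phenyl}-2-methyl-5-oxo-1-(prop-2-en-1-yl)cycloheptane-1-carbaldehyde (C4 and C6 epimers) | C=CC[C@]1(C=O)CC(OC)C(=O)C(OC)[C@H](c2ccc(OC)c(O[Si](C(C)C)(C(C)C)C(C)C)c2)[C@H]1C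
F3 | step 10 | (1S,3R,5S,6R,7S,8S)-8-hydroxy-1,3-dimethoxy-7-{4-methoxy-3-[tri(propan-2-yl)silyloxy]phenyl}-6-methyl-5-(prop-2-en-1-yl)bicyclo[3.2.1]octan-2-one | C=CC[C@]12C[C@@H](OC)C(=O)[C@](OC)([C@H](c3ccc(OC)c(O[Si](C(C)C)(C(C)C)C(C)C)c3)[C@H]1C)[C@H]2O
F4 | step 12 | C3–C4 enone of 18: 1,3-dimethoxy-7-{4-methoxy-3-[tri(propan-2-yl)silyloxy]phenyl}-6-methyl-5-(prop-2-en-1-yl)-8-(triethylsilyloxy)bicyclo[3.2.1]oct-3-en-2-one, other centres as in 18 | C=CC[C@]12C=C(OC)C(=O)[C@](OC)([C@H](c3ccc(OC)c(O[Si](C(C)C)(C(C)C)C(C)C)c3)[C@H]1C)[C@H]2O[Si](CC)(CC)CC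
F5 | step 12 | C3–C4 enone of 21: 8-hydroxy-7-(3-hydroxy-4-methoxyphenyl)-1,3-dimethoxy-6-methyl-5-(prop-2-en-1-yl)bicyclo[3.2.1]oct-3-en-2-one, other centres as in 21 | C=CC[C@]12C=C(OC)C(=O)[C@](OC)([C@H](c3ccc(OC)c(O)c3)[C@H]1C)[C@H]2O
F6 | step 9 | chlorido{4-methoxy-3-[tri(propan-2-yl)silyloxy]phenyl}zinc | COc1ccc([Zn]Cl)cc1O[Si](C(C)C)(C(C)C)C(C)C
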